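**Strategy.** The route rests on cutting the unbranched alkyl tail between C5′ and C6′ (numbered from the acetoxy carbon C1′), a bond remote from every heteroatom and from the cyclopent-2-enone ring. That insulation allows a late Pd–NHC Negishi sp3–sp3 coupling to join n-octylzinc bromide (C6′–C13′) to a stereochemically complete 5-bromopentyl precursor that already carries the C1′ acetate, the C5 tertiary carbinol, the silylated C4 carbinol and the enone. Neither carbon is polarised in the target, so one is umpoled as zinc. The precursor takes three steps from (R)-4-silyloxycyclopentenone: C4 is bought, an anti boron aldol sets C1′, and a Rubottom oxidation anti to the C4 silyl ether sets C5.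

Key step: step 4

Remark: ring atoms are numbered C1 (C=O), C2=C3, C4 (CHOH), C5 (quaternary carbinol); side-chain atoms C1′ (acetoxy carbon) to C13′ (methyl).
Remark: 5-bromopentanal (2) and n-octylzinc bromide solution in THF (9) are assumed to be purchased; 2 is distilled before use.

Step 1
Reactants: 1 (R)-4-[(tert-butyldimethylsilyl)oxy]cyclopent-2-en-1-one; 2 5-bromopentanal
Product: 4 (4S,5R)-5-[(1S)-5-bromo-1-hydroxypentyl]-4-[(tert-butyldimethylsilyl)oxy]cyclopent-2-en-1-one, via dicyclohexylboron dienolate 3 (not isolated)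
Conditions: c-Hex2BCl, Et3N, Et2O, 0 °C; then 2, −78 °C; MeOH, pH 7 buffer, H2O2, 0 °C
Reagents that add atoms: none
Why: Boron-mediated aldol reaction: soft enolisation at the α′-CH2 should give the ring-locked E(O)-enol borinate 3, which adds to 2 through a compact six-membered chair transition state (anti-selective, fixing C1′ as S) on the ring face opposite the C4 silyl ether (side chain trans at C5), while loss of the β-silyloxy group is disfavoured because it would create an antiaromatic cyclopentadienone.

Step 2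
Reactants: 4 (4S,5R)-5-[(1S)-5-bromo-1-hydroxypentyl]-4-[(tert-butyldimethylsilyl)oxy]cyclopent-2-en-1-one
Product: 7 (4S,5R)-5-[(1S)-5-bromo-1-hydroxypentyl]-4-[(tert-butyldimethylsilyl)oxy]-5-hydroxycyclopent-2-en-1-one, via bis-silyl dienol ether 5 (not isolated), via tris-silyl silyloxy ketone 6 (not isolated)
Conditions: TMSCl, LDA, THF, −78 °C; cold pentane filtration; mCPBA, CH2Cl2, −40 °C; aq. citric acid, MeOH, 0 °C
Reagents that add atoms: mCPBA (3-chloroperoxybenzoic acid), OOC(=O)c1cccc(Cl)c1
Why: Rubottom oxidation: kinetic deprotonation of the only α′-hydrogen (C5–H) with in situ silylation should give the cross-conjugated 2-silyloxydiene 5 (the C1′ hydroxyl is silylated in the same operation), whose enol-ether double bond is epoxidised by the peracid on the face anti to the C4 silyl ether, so that after silyl migration and mild acid hydrolysis of the two trimethylsilyl ethers the new C5 hydroxyl is trans to the C4 oxygen, the side chain is cis to it and the secondary TBS ether is retained.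

Step 3
Reactants: 7 (4S,5R)-5-[(1S)-5-bromo-1-hydroxypentyl]-4-[(tert-butyldimethylsilyl)oxy]-5-hydroxycyclopent-2-en-1-one
Product: 8 (1S)-5-bromo-1-[(1R,5S)-5-[(tert-butyldimethylsilyl)oxy]-1-hydroxy-2-oxocyclopent-3-en-1-yl]pentyl acetate
Conditions: Ac2O, pyridine, DMAP (cat.), CH2Cl2, 0 °C
Reagents that add atoms: acetic anhydride, CC(=O)OC(C)=O
Why: Nucleophile-catalysed acylation (DMAP) should discriminate the secondary C1′ hydroxyl from the hindered tertiary α-ketol hydroxyl at C5, and the resulting β-acetoxy ketone cannot eliminate because C5 is quaternary.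

Step 4
Reactants: 8 (1S)-5-bromo-1-[(1R,5S)-5-[(tert-butyldimethylsilyl)oxy]-1-hydroxy-2-oxocyclopent-3-en-1-yl]pentyl acetate; 9 n-octylzinc bromide
Product: 10 (1S)-1-[(1R,5S)-5-[(tert-butyldimethylsilyl)oxy]-1-hydroxy-2-oxocyclopent-3-en-1-yl]tridecyl acetate
Conditions: Pd-PEPPSI-IPr (2 mol %), LiBr, THF/DMI, rt
Reagents that add atoms: none
Why: Alkyl–alkyl Negishi cross-coupling: Pd(0)–NHC inserts into the primary C5′–Br bond, the octyl group is transferred from zinc (LiBr-activated zincate) and reductive elimination forges the C5′–C6′ sp3–sp3 bond, the bulky carbene ligand letting reductive elimination outrun β-hydride elimination. The closest known reaction type is the room-temperature Pd–NHC coupling of functionalised primary alkyl bromides with alkylzinc halides. No ring is closed and no stereocentre is formed, so C4, C5 and C1′ are carried through unchanged. The selectivity needed is chemoselectivity for the C–Br bond over the enone, the acetate, the silyl ether and the free tertiary hydroxyl. It should be secured by the low basicity and nucleophilicity of the alkylzinc halide (no 1,2- or 1,4-addition without Cu or Ni, no acyl transfer), by the neutral base-free medium (no retro-aldol cleavage or acetyl migration) and by the three-methylene spacer between C5′ and the nearest oxygenated carbon.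

Step 5
Reactants: 10 (1S)-1-[(1R,5S)-5-[(tert-butyldimethylsilyl)oxy]-1-hydroxy-2-oxocyclopent-3-en-1-yl]tridecyl acetate
Product: 11 (1S)-1-[(1S,5S)-1,5-dihydroxy-2-oxocyclopent-3-en-1-yl]tridecyl acetate (target)
Conditions: HF·pyridine, pyridine, THF, 0 °C → rt
Reagents that add atoms: none
Why: Fluoride-mediated desilylation with buffered HF·pyridine should remove the secondary TBS ether under mildly acidic, base-free conditions in which the acetate neither migrates nor is cleaved and the β-hydroxy enone does not suffer retro-aldol cleavage or elimination; no stereocentre is touched.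

**Compound list**

1 | (R)-4-[(tert-butyldimethylsilyl)oxy]cyclopent-2-en-1-one | O=C1C=C[C@H](O[Si](C)(C)C(C)(C)C)C1 | starting material
2 | 5-bromopentanal | O=CCCCCBr | starting material
3 | dicyclohexyl{[(5S)-5-[(tert-butyldimethylsilyl)oxy]cyclopenta-1,3-dien-2-yl]oxy}borane (boron dienolate of 1) | C1CCC(CC1)B(OC2=C[C@@H](O[Si](C)(C)C(C)(C)C)C=C2)C3CCCCC3 | intermediate
4 | (4S,5R)-5-[(1S)-5-bromo-1-hydroxypentyl]-4-[(tert-butyldimethylsilyl)oxy]cyclopent-2-en-1-one | O=C1C=C[C@H](O[Si](C)(C)C(C)(C)C)[C@H]1[C@@H](O)CCCCBr | intermediate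
5 | tert-butyl{[(1S)-2-[(1S)-5-bromo-1-[(trimethylsilyl)oxy]pentyl]-3-[(trimethylsilyl)oxy]cyclopenta-2,4-dien-1-yl]oxy}dimethylsilane | C[Si](C)(C)OC1=C([C@@H](O[Si](C)(C)C)CCCCBr)[C@@H](O[Si](C)(C)C(C)(C)C)C=C1 | intermediate
6 | (4S,5R)-5-[(1S)-5-bromo-1-[(trimethylsilyl)oxy]pentyl]-4-[(tert-butyldimethylsilyl)oxy]-5-[(trimethylsilyl)oxy]cyclopent-2-en-1-one | O=C1C=C[C@H](O[Si](C)(C)C(C)(C)C)[C@]1(O[Si](C)(C)C)[C@@H](O[Si](C)(C)C)CCCCBr | intermediate
7 | (4S,5R)-5-[(1S)-5-bromo-1-hydroxypentyl]-4-[(tert-butyldimethylsilyl)oxy]-5-hydroxycyclopent-2-en-1-one | O=C1C=C[C@H](O[Si](C)(C)C(C)(C)C)[C@]1(O)[C@@H](O)CCCCBr | intermediate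
8 | (1S)-5-bromo-1-[(1R,5S)-5-[(tert-butyldimethylsilyl)oxy]-1-hydroxy-2-oxocyclopent-3-en-1-yl]pentyl acetate | O=C1C=C[C@H](O[Si](C)(C)C(C)(C)C)[C@]1(O)[C@@H](OC(C)=O)CCCCBr | intermediate
9 | n-octylzinc bromide | CCCCCCCC[Zn]Br | starting material
10 | (1S)-1-[(1R,5S)-5-[(tert-butyldimethylsilyl)oxy]-1-hydroxy-2-oxocyclopent-3-en-1-yl]tridecyl acetate | O=C1C=C[C@H](O[Si](C)(C)C(C)(C)C)[C@]1(O)[C@@H](OC(C)=O)CCCCCCCCCCCC | intermediate
11 | (1S)-1-[(1S,5S)-1,5-dihydroxy-2-oxocyclopent-3-en-1-yl]tridecyl acetate, i.e. (4S,5S)-5-[(1S)-1-acetoxytridecyl]-4,5-dihydroxycyclopent-2-en-1-one | CCCCCCCCCCCC[C@H](OC(C)=O)[C@]1(O)C(=O)C=C[C@@H]1O | target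

**Total step count:** 5
**Longest linear sequence:** 5 steps (1 → 4 → 7 → 8 → 10 → 11)

**Steps most likely to fail**

1. Step 2. The silyloxycyclopentadiene may not survive until it is oxidised: a [1,5]-hydrogen shift of C4–H or acid-promoted ionisation of its allylic silyl ethers would erase C4 or C1′, and the peracid would then act on a scrambled diene. The fallback avoids the cyclopentadiene and the peracid altogether. It sets out from 4, which is silylated at the C1′ hydroxyl (TESCl, imidazole, DMF) to the triethylsilyl ether F1. F1 is deprotonated with KHMDS in THF at −78 °C to the potassium dienolate F2, and this is hydroxylated in the same flask with 2-(phenylsulfonyl)-3-phenyloxaziridine, anti to the C4 silyl ether, to the C5 hydroxy ketone F3. Selective removal of the triethylsilyl group (AcOH, THF, water) comes back to the route at 7.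

2. Step 4. The organozinc may be protonated by the tertiary hydroxyl; the resulting zinc alkoxide may trigger acetyl migration or retro-aldol cleavage; the enone may take up the alkyl group; or the alkylpalladium may lose hydride. The fallback makes the same C5′–C6′ bond before the sensitive core exists. It sets out from 2, which is acetalised (ethylene glycol, p-TsOH, toluene, reflux) to 2-(4-bromobutyl)-1,3-dioxolane F4. F4 is coupled with 9 under the same Pd–NHC Negishi conditions to 2-dodecyl-1,3-dioxolane F5, and aqueous HCl in acetone releases tridecanal F6. F6 then follows the chemistry of steps 1 to 3: boron aldol with 1 (through 3) to the aldol F7, silylation to the silyl dienol ether F8, peracid oxidation to the silyloxy ketone F9 and acid hydrolysis to the diol F10. Acetylation of F10 (Ac2O, pyridine, DMAP) comes back to the route at 10.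

3. Step 1. Boron enolisation may erode the anti/syn control at C1′ or destroy the substrate (loss of silanol towards a cyclopentadienone, conjugate addition of chloride to the enone). The fallback replaces the metal enolate by a silyl enol ether and a Lewis-acid aldol. It sets out from 1, which is converted by soft enolisation (TMSOTf, Et3N, CH2Cl2, −78 °C) into the silyl dienol ether F11. F11 is used cold in a Mukaiyama aldol addition to 2 (BF3·OEt2, CH2Cl2, −78 °C), again anti to the C4 silyl ether, and comes back to the route at 4 after chromatographic removal of any C1′ epimer.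

**Further compounds**

F1 | step 2 | (4S,5R)-5-[(1S)-5-bromo-1-[(triethylsilyl)oxy]pentyl]-4-[(tert-butyldimethylsilyl)oxy]cyclopent-2-en-1-one | O=C1C=C[C@H](O[Si](C)(C)C(C)(C)C)[C@H]1[C@@H](O[Si](CC)(CC)CC)CCCCBr
F2 | step 2 | potassium dienolate of F1 | [K]OC1=C([C@@H](O[Si](CC)(CC)CC)CCCCBr)[C@@H](O[Si](C)(C)C(C)(C)C)C=C1
F3 | step 2 | (4S,5R)-5-[(1S)-5-bromo-1-[(triethylsilyl)oxy]pentyl]-4-[(tert-butyldimethylsilyl)oxy]-5-hydroxycyclopent-2-en-1-one | O=C1C=C[C@H](O[Si](C)(C)C(C)(C)C)[C@]1(O)[C@@H](O[Si](CC)(CC)CC)CCCCBr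
F4 | step 4 | 2-(4-bromobutyl)-1,3-dioxolane | BrCCCCC1OCCO1
F5 | step 4 | 2-dodecyl-1,3-dioxolane | CCCCCCCCCCCCC1OCCO1
F6 | step 4 | tridecanal | CCCCCCCCCCCCC=O
F7 | step 4 | (4S,5R)-4-[(tert-butyldimethylsilyl)oxy]-5-[(1S)-1-hydroxytridecyl]cyclopent-2-en-1-one | O=C1C=C[C@H](O[Si](C)(C)C(C)(C)C)[C@H]1[C@@H](O)CCCCCCCCCCCC
F8 | step 4 | tert-butyldimethyl{[(1S)-3-[(trimethylsilyl)oxy]-2-[(1S)-1-[(trimethylsilyl)oxy]tridecyl]cyclopenta-2,4-dien-1-yl]oxy}silane | C[Si](C)(C)OC1=C([C@@H](O[Si](C)(C)C)CCCCCCCCCCCC)[C@@H](O[Si](C)(C)C(C)(C)C)C=C1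
F9 | step 4 | (4S,5R)-4-[(tert-butyldimethylsilyl)oxy]-5-[(trimethylsilyl)oxy]-5-[(1S)-1-[(trimethylsilyl)oxy]tridecyl]cyclopent-2-en-1-one | O=C1C=C[C@H](O[Si](C)(C)C(C)(C)C)[C@]1(O[Si](C)(C)C)[C@@H](O[Si](C)(C)C)CCCCCCCCCCCC
F10 | step 4 | (4S,5R)-4-[(tert-butyldimethylsilyl)oxy]-5-hydroxy-5-[(1S)-1-hydroxytridecyl]cyclopent-2-en-1-one | O=C1C=C[C@H](O[Si](C)(C)C(C)(C)C)[C@]1(O)[C@@H](O)CCCCCCCCCCCC
F11 | step 1 | tert-butyldimethyl{[(1S)-3-[(trimethylsilyl)oxy]cyclopenta-2,4-dien-1-yl]oxy}silane | C[Si](C)(C)OC1=C[C@@H](O[Si](C)(C)C(C)(C)C)C=C1
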